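The easy step is a single column: substrate in the oak run.

| flask | substrate | partner | remark | time |
|---|---|---|---|---|
| ash | 12 mM | 37.5 mM | run made earlier |  |
| oak | 19 mM | 37.5 mM | run made earlier |  |
| elm | 25 mM | 19 mM | run made earlier |  |
| flask | 25 mM | 37.5 mM |  | 25 h |

- ash (time / h: substrate / %, first product / %, other mono adduct / %): 4.00: 83, 9, 8; 8.00: 69, 13, 12; 10.0: 63, 16, 15; 15.0: 54, 21, 18; 20.0: 46, 24, 24; 25.0: 36, 20, 24
- oak (time / h: substrate / %, first product / %, other mono adduct / %): 2.00: 91, 5, 3; 3.00: 85, 8, 6; 5.00: 83, 11, 8; 8.00: 73, 14, 14; 10.0: 64, 14, 17; 15.0: 55, 20, 20; 25.0: 39, 26, 23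
- elm (time / h: substrate / %, first product / %, other mono adduct / %): 2.00: 96, 3, 0; 6.00: 88, 7, 5; 12.0: 80, 12, 11; 20.0: 71, 11, 13; 25.0: 65, 17, 16

(each reading ± 1.5 percentage points)

- the numbers in the tables scatter by 1.5 percentage points (one standard deviation)

- how much substrate there is at 25 h, in percent of the substrate charged
- how much first product there is at 25 h, in percent of the substrate charged
- how much other mono adduct there is at 25 h, in percent of the substrate charged
- how much bis adduct there is at 25 h, in percent of the substrate charged

Oak ends with substrate at 39% after 25.0 h. If each substrate lost takes one partner, oak's mean partner is 31.7 mM. The pair constant 1.19 L mol⁻¹ h⁻¹ is the log loss of substrate per unit of mean partner and per hour. Elm, with half the partner, reads 1.18 L mol⁻¹ h⁻¹ by the same reckoning.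

This reckoning climbs a ladder for the flask, the loss of substrate first. With partner held at its charge, a pseudo-first-order picture, substrate halves in 15.6 h. That is shorter than the 25 h asked, and this round leaves 32.8%. Putting that answer back, the flask's reckoned mean partner is 77.6% of its charge. The half-life stretches to 20.0 h, and substrate comes to 42.1%.

The next rung is the gap that the columns leave, read here as a leak out of the mono adducts. Oak's gap of 12.0% reads as a half-life of 35.4 h, longer than the flask's time and longer than the reckoned half-life of substrate. Carried over to the flask, this reckoning puts the gap near 11.4%.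

The forecast gives substrate 42%, first product 25%, other mono adduct 23% and bis adduct 10%. Its ground for the substrate rate: “so it is first order in partner and barely depends on substrate charge”.

The flask gives substrate 42.6%, first product 20.7%, other mono adduct 24.0% and bis adduct 6.57%, each within the forecast's margin.

    substrate + partner → first product (k = 0.730 L mol⁻¹ h⁻¹)
    substrate + partner → other mono adduct (k = 0.540 L mol⁻¹ h⁻¹)
    partner + first product → bis adduct (k = 0.640 L mol⁻¹ h⁻¹)
    partner + other mono adduct → bis adduct (k = 0.0470 L mol⁻¹ h⁻¹)
    partner → decomposed reagent (k = 0.00270 h⁻¹)
    first product ⇌ isomer of the product (K = 2.70, k = 0.0170 h⁻¹)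

At 25.0 h the flask keeps 53% of its partner, and the mean of that and the charge, with the pair constant, gives substrate 42.8%. A flask charged with 52.9 mM partner has bis adduct moved by 5 points from this flask's. The neighbour flask with 64 mM partner keeps 58.5% of it at 25.0 h, so the same mean with the pair constant gives 22.1% substrate, and that flask holds 22.1%.

All runs are simulated on assumed constants; scatter was added.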